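A small charge of starting material sits under a held gas that must dissolve before it can react. Does the run time finish the job?

starting material 0.0020 M; gas phase 0.46 mM (held); time 25 min

    starting material + dissolved gas → product (k1 = 110 M⁻¹ s⁻¹)
    starting material ⇌ dormant form (K2 = 1.2, k2 = 2.4 s⁻¹)
    gas phase ⇌ dissolved gas, rate k3*(csat - [dissolved gas]) (k3 = 0.23 s⁻¹, csat = 0.46 mM)

- amount of product at 25 min, in percent of the starting material charged
- amount of product if the flask were left three thousand times as long, in percent of the starting material charged

*What happens in the opening moments?* Starting material shares itself with the dormant form, with a relaxation half-life of 0.158 s. That is far shorter than the drain reckoned below, so I hold 45.5% of whatever is unconverted as starting material.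

*Is the gas there?* Not at the start. Step 1 uses dissolved gas with a rate constant of 0.100 s⁻¹ at the full charge, while transfer restores it with 0.23 s⁻¹, which is faster. The use constant shrinks with the charge, so the comparison drifts towards transfer and dissolved gas climbs to saturation.

*Your number?* The drain lifetime, the time in which the unconverted fraction of the charge falls by a factor e with dissolved gas at saturation: 43.5 s. This is a pseudo-first-order decay. The run spans 34.5 lifetimes, so I commit to 100 percent product.

*The weak spot?* Early on, dissolved gas stands near 69.7% of saturation, which stretches the lifetime. Even so, the run spans 24.0 stretched lifetimes.

*And the long wait?* Step 1 runs one way and the dormant form returns through starting material, so I again say 100 percent.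

The forecast gives 100% and 100%, on these grounds: “nothing limits conversion”.

The flask gives 100% and 100%. At 2.50 min, or 3.45 lifetimes, the drain lifetime leaves 3.18% unconverted, but this flask holds more: 5.36% as starting material and dormant form. Changing one setting at a time, all else held, the answer stays within 5 points down to a time of at least 3.1 min and up to a charge of at least 0.016 M.

The neighbour flask, charged with 5.0 × 10⁻⁴ M, has the same lifetime, since the charge does not enter it, and so again spans 34.5 lifetimes. It gives 100% product, with 0% of its starting material left.

The constants were chosen freely.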